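**Retrosynthetic overview**

1. Labels: ring A carries one OH (a1 OH, a3 chain carbon C14, a5 ether O); ring B carries two OH (b1 ether O, b2 and b4 OH, b6 chain carbon C1); the chain C1–C14 runs from b6 to a3.
2. Feature used: C1 is benzylic on b6, next to the ether-bearing b1. After FGI to C1=C2, the C1–C2 bond is therefore traced back to a CH2–SO2–CH2 unit: the 20-membered carbocycle comes from the 21-membered benzylic sulfone 16 by Ramberg–Bäcklund loss of SO2.
3. Sulfone 16 comes from sulfide 14, whose S–C1 bond is made by attack of the chain-end thiolate on the benzylic bromide (closure of the 21-membered thia-ring).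
4. The open-chain precursor comes from an Ullmann ether (a5–O–b1) between bromoaldehyde 2 and phenol 8; 8 comes from a Wittig reaction (C13=C14) of 3-hydroxy-5-methoxybenzaldehyde with a C12 phosphonium salt, then hydrogenation.
5. Ring order: rings A and B are bought; the 21-membered thia-ring closes in step 9 and is contracted to the 20-membered ring in step 11; hydrogenation and O-demethylation finish the route.

Key step: step 11

Remark on the chemistry: the target has no stereocentre. The Wittig alkene 7 is drawn Z and the Ramberg–Bäcklund alkene 19 is drawn E; whichever isomers form, both double bonds are hydrogenated later.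

**Route**

Step 1
Reactants: 1 3,5-dimethoxybenzaldehyde
Product: 2 2-bromo-3,5-dimethoxybenzaldehyde
Conditions: NBS, MeCN, 0 °C → rt
Reagents that add atoms: N-bromosuccinimide, O=C1CCC(=O)N1Br
Why: Electrophilic aromatic bromination should go to C2, which is ortho to one methoxy group and para to the other, because C4 between the two methoxy groups is more hindered.

Step 2
Reactants: 3 12-bromododecan-1-ol
Product: 4 (12-hydroxydodecyl)triphenylphosphonium bromide
Conditions: PPh3, MeCN, reflux
Reagents that add atoms: triphenylphosphine, c1ccc(cc1)P(c1ccccc1)c1ccccc1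
Why: SN2 quaternisation of triphenylphosphine by the primary bromide should proceed cleanly, the free hydroxyl being inert.

Step 3
Reactants: 4 (12-hydroxydodecyl)triphenylphosphonium bromide; 5 3-hydroxy-5-methoxybenzaldehyde
Product: 7 3-[(Z)-13-hydroxytridec-1-en-1-yl]-5-methoxyphenol, via ylide alkoxide 6 (not isolated)
Conditions: 4 (2.5 equiv), NaN(SiMe3)2 (5.0 equiv), THF, 0 °C; then 5, 0 °C → rt
Reagents that add atoms: none
Why: Wittig olefination with a non-stabilised ylide, made with two equivalents of base per salt and used in excess to absorb the phenol proton of 5, should give mainly the Z alkene because the meta-phenoxide is not conjugated with the aldehyde.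

Step 4
Reactants: 7 3-[(Z)-13-hydroxytridec-1-en-1-yl]-5-methoxyphenol
Product: 8 3-(13-hydroxytridecyl)-5-methoxyphenol
Conditions: H2 (1 atm), 10% Pd/C, EtOAc/EtOH, rt
Reagents that add atoms: none
Why: Catalytic hydrogenation should saturate the styrenyl double bond of either geometry without touching the phenol, the methyl ether or the primary alcohol.

Step 5
Reactants: 8 3-(13-hydroxytridecyl)-5-methoxyphenol; 2 2-bromo-3,5-dimethoxybenzaldehyde
Product: 9 2-[3-(13-hydroxytridecyl)-5-methoxyphenoxy]-3,5-dimethoxybenzaldehyde
Conditions: CuI (20 mol %), N,N-dimethylglycine hydrochloride, Cs2CO3, 1,4-dioxane, 100 °C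
Reagents that add atoms: none
Why: Ullmann-type copper-catalysed diaryl ether synthesis should work because the ortho-formyl group assists insertion of copper into the C–Br bond and the carbonate deprotonates only the phenol, leaving the primary alcohol a spectator.

Step 6
Reactants: 9 2-[3-(13-hydroxytridecyl)-5-methoxyphenoxy]-3,5-dimethoxybenzaldehyde
Product: 10 S-{13-[3-(2-formyl-4,6-dimethoxyphenoxy)-5-methoxyphenyl]tridecyl} ethanethioate
Conditions: PPh3, DIAD, THF, 0 °C; then 9 and AcSH, 0 °C → rt
Reagents that add atoms: thioacetic acid, CC(=O)S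
Why: Mitsunobu thioesterification should replace the primary hydroxyl by thioacetate in an SN2 step, since thioacetic acid is an acidic pronucleophile and the aryl aldehyde and ethers are inert to the preformed betaine.

Step 7
Reactants: 10 S-{13-[3-(2-formyl-4,6-dimethoxyphenoxy)-5-methoxyphenyl]tridecyl} ethanethioate
Product: 11 S-{13-[3-(2-(hydroxymethyl)-4,6-dimethoxyphenoxy)-5-methoxyphenyl]tridecyl} ethanethioate
Conditions: NaBH4 (0.6 equiv), THF/EtOH, −20 °C; AcOH quench
Reagents that add atoms: none
Why: Borohydride reduction of the aryl aldehyde is much faster than hydride or alkoxide attack on a thioester, so a limited charge of NaBH4 at low temperature with an acidic quench should leave the remote thioacetate intact.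

Step 8
Reactants: 11 S-{13-[3-(2-(hydroxymethyl)-4,6-dimethoxyphenoxy)-5-methoxyphenyl]tridecyl} ethanethioate
Product: 12 S-{13-[3-(2-(bromomethyl)-4,6-dimethoxyphenoxy)-5-methoxyphenyl]tridecyl} ethanethioate
Conditions: CBr4, PPh3, CH2Cl2, 0 °C
Reagents that add atoms: tetrabromomethane, BrC(Br)(Br)Br
Why: The Appel reaction should convert the benzylic alcohol to the bromide under neutral conditions that a thioacetate tolerates.

Step 9
Reactants: 12 S-{13-[3-(2-(bromomethyl)-4,6-dimethoxyphenoxy)-5-methoxyphenyl]tridecyl} ethanethioate
Product: 14 macrocyclic sulfide (21-membered thia-ring; tri-O-methyl), via potassium thiolate 13 (not isolated)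
Conditions: K2CO3, degassed MeOH/THF 1:1, syringe-pump addition of 12 (final ca. 1 mM), rt, Ar
Reagents that add atoms: none
Why: Methanolysis of the thioacetate releases the thiolate, which under high dilution should displace the tethered benzylic bromide in an intramolecular SN2 reaction (21-membered closure) far faster than methoxide can attack that bromide.

Step 10
Reactants: 14 macrocyclic sulfide (21-membered thia-ring; tri-O-methyl)
Product: 16 macrocyclic benzylic sulfone, via sulfoxide 15 (not isolated)
Conditions: mCPBA (2.3 equiv), NaHCO3, CH2Cl2, 0 °C → rt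
Reagents that add atoms: 3-chloroperoxybenzoic acid, OOC(=O)c1cccc(Cl)c1
Why: Stepwise peracid oxidation of sulfur (sulfide to sulfoxide to sulfone) should be much faster at 0 °C than any oxidation of the methoxy-substituted arenes.

Step 11
Reactants: 16 macrocyclic benzylic sulfone
Product: 19 (E)-macrocyclic alkene (20-membered; C1=C2; tri-O-methyl), via α-bromo sulfone 17 (not isolated), via episulfone 18 (not isolated)
Conditions: KOH/Al2O3, CBr2F2, t-BuOH/CH2Cl2, 5 °C → rt
Reagents that add atoms: none
Why: This is the Ramberg–Bäcklund reaction with in situ halogenation (Meyers–Chan conditions): hydroxide deprotonates the more acidic benzylic carbon C1, the carbanion takes bromine from CBr2F2 to give 17, and deprotonation at C2 followed by 1,3-displacement of bromide gives episulfone 18, which loses SO2 cheletropically to leave the C1=C2 double bond. The closest known reaction type is the ring contraction of macrocyclic and cyclophane sulfones, benzyl alkyl sulfones included, to cycloalkenes under these conditions. The only ring that closes is the three-membered episulfone (3-exo-tet at C1); the 20-membered carbocycle arises from the existing 21-membered ring by contraction, so the carbon–carbon bond forms without a macrocyclisation event. No stereocentre remains in 19, because the two transient centres of 18 vanish with SO2; the base-equilibrated trans episulfone should favour the E alkene, and the geometry is erased in step 12 anyway. The selectivity needed is halogenation at a sulfone α-carbon rather than on the electron-rich arenes, which is secured because CBr2F2 transfers bromine only to carbanions and the benzylic C1–H is the most acidic site; difluorocarbene, unlike dichlorocarbene, is too unreactive to add to the styrene formed.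

Step 12
Reactants: 19 (E)-macrocyclic alkene (20-membered; C1=C2; tri-O-methyl)
Product: 20 saturated macrocyclic diaryl ether trimethyl ether
Conditions: H2 (1 atm), 10% Pd/C, EtOAc, rt
Reagents that add atoms: none
Why: Catalytic hydrogenation should reduce the styrenyl double bond of either geometric isomer, with the aryl ethers inert and no sulfur left to poison the catalyst.

Step 13
Reactants: 20 saturated macrocyclic diaryl ether trimethyl ether
Product: 21 CNP0173380.0 (target triol)
Conditions: BBr3, CH2Cl2, −78 °C → rt; then aqueous NaHCO3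
Reagents that add atoms: none
Why: BBr3 demethylation (Lewis acid complexation, then bromide attack on methyl) should cleave the three aryl methyl ethers while the diaryl ether, which has no sp3 carbon on oxygen, stays intact.

**Compound list**

1 | 3,5-dimethoxybenzaldehyde | COc1cc(C=O)cc(OC)c1 | starting material
2 | 2-bromo-3,5-dimethoxybenzaldehyde | COc1cc(OC)c(Br)c(C=O)c1 | intermediate
3 | 12-bromododecan-1-ol | OCCCCCCCCCCCCBr | starting material
4 | (12-hydroxydodecyl)triphenylphosphonium bromide | [Br-].OCCCCCCCCCCCC[P+](c1ccccc1)(c1ccccc1)c1ccccc1 | intermediate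
5 | 3-hydroxy-5-methoxybenzaldehyde | COc1cc(O)cc(C=O)c1 | starting material
6 | sodium 12-(triphenylphosphoranylidene)dodecan-1-olate (ylide alkoxide, not isolated) | [Na+].[O-]CCCCCCCCCCCC=P(c1ccccc1)(c1ccccc1)c1ccccc1 | intermediate
7 | 3-[(Z)-13-hydroxytridec-1-en-1-yl]-5-methoxyphenol (E isomer may accompany it) | COc1cc(O)cc(/C=C\CCCCCCCCCCCO)c1 | intermediate
8 | 3-(13-hydroxytridecyl)-5-methoxyphenol | COc1cc(O)cc(CCCCCCCCCCCCCO)c1 | intermediate
9 | 2-[3-(13-hydroxytridecyl)-5-methoxyphenoxy]-3,5-dimethoxybenzaldehyde | COc1cc(CCCCCCCCCCCCCO)cc(Oc2c(OC)cc(OC)cc2C=O)c1 | intermediate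
10 | S-{13-[3-(2-formyl-4,6-dimethoxyphenoxy)-5-methoxyphenyl]tridecyl} ethanethioate | CC(=O)SCCCCCCCCCCCCCc1cc(OC)cc(Oc2c(OC)cc(OC)cc2C=O)c1 | intermediate
11 | S-{13-[3-(2-(hydroxymethyl)-4,6-dimethoxyphenoxy)-5-methoxyphenyl]tridecyl} ethanethioate | CC(=O)SCCCCCCCCCCCCCc1cc(OC)cc(Oc2c(OC)cc(OC)cc2CO)c1 | intermediate
12 | S-{13-[3-(2-(bromomethyl)-4,6-dimethoxyphenoxy)-5-methoxyphenyl]tridecyl} ethanethioate | CC(=O)SCCCCCCCCCCCCCc1cc(OC)cc(Oc2c(OC)cc(OC)cc2CBr)c1 | intermediate
13 | potassium 13-[3-(2-(bromomethyl)-4,6-dimethoxyphenoxy)-5-methoxyphenyl]tridecane-1-thiolate (not isolated) | [K+].[S-]CCCCCCCCCCCCCc1cc(OC)cc(Oc2c(OC)cc(OC)cc2CBr)c1 | intermediate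
14 | macrocyclic sulfide: b6–CH2–S–(CH2)13–a3, rings joined by the a5–O–b1 ether, OMe on a1, b2 and b4 (21-membered ring) | COc1cc2cc(c1)Oc1c(OC)cc(OC)cc1CSCCCCCCCCCCCCC2 | intermediate
15 | macrocyclic sulfoxide of 14 (racemic at sulfur, not isolated) | COc1cc2cc(c1)Oc1c(OC)cc(OC)cc1CS(=O)CCCCCCCCCCCCC2 | intermediate
16 | macrocyclic benzylic sulfone: b6–CH2–SO2–(CH2)13–a3, a5–O–b1 ether, OMe on a1, b2 and b4 (21-membered ring) | COc1cc2cc(c1)Oc1c(OC)cc(OC)cc1CS(=O)(=O)CCCCCCCCCCCCC2 | intermediate
17 | α-bromo sulfone: 16 with Br on benzylic C1 (racemic, not isolated) | COc1cc2cc(c1)Oc1c(OC)cc(OC)cc1C(Br)S(=O)(=O)CCCCCCCCCCCCC2 | intermediate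
18 | trans-episulfone: thiirane 1,1-dioxide spanning C1 and C2 (racemic, one enantiomer drawn, not isolated) | COc1cc2cc(c1)Oc1c(OC)cc(OC)cc1[C@H]1[C@H](CCCCCCCCCCCC2)S1(=O)=O | intermediate
19 | (E)-macrocyclic alkene: 20-membered ring with C1=C2, a5–O–b1 ether, OMe on a1, b2 and b4 (Z isomer may accompany it) | COc1cc2cc(c1)Oc1c(OC)cc(OC)cc1/C=C/CCCCCCCCCCCC2 | intermediate
20 | saturated 20-membered macrocycle, tri-O-methyl ether of the target | COc1cc2cc(c1)Oc1c(OC)cc(OC)cc1CCCCCCCCCCCCCC2 | intermediate
21 | CNP0173380.0: 20-membered diaryl ether macrocycle, OH on a1, b2 and b4, saturated C1–C14 chain from b6 to a3 | Oc1cc2cc(c1)Oc1c(O)cc(O)cc1CCCCCCCCCCCCCC2 | target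

**Step count**

Total steps: 13. Longest linear sequence: 12 steps (steps 2–13, from 12-bromododecan-1-ol 3 to 21); step 1 is the one-step branch that supplies ring B.

**Steps most likely to fail**

Step 11 (Ramberg–Bäcklund contraction). What may go wrong: a second bromination at the benzylic carbon before the slower deprotonation on the unactivated chain side, giving vinyl bromide or stalled α-bromo sulfone, or capture of difluorocarbene by the electron-rich styrene. The fallback forms the same C1=C2 bond by ring-closing metathesis. It sets out from 9 and comes back at 19.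
- Compound 9 would be oxidised with Dess–Martin periodinane in CH2Cl2 to the dialdehyde 2-[3-methoxy-5-(13-oxotridecyl)phenoxy]-3,5-dimethoxybenzaldehyde F1.
- Both aldehydes would be methylenated with Ph3P=CH2 (from methyltriphenylphosphonium bromide and KOC(CH3)3 in THF) to the diene 1-ethenyl-3,5-dimethoxy-2-[3-methoxy-5-(tetradec-13-en-1-yl)phenoxy]benzene F2.
- Metathesis of F2 with the second-generation Grubbs catalyst RuCl2(=CHPh)(H2IMes)(PCy3) at about 1 mM in refluxing CH2Cl2 should join the styrene and the terminal alkene with loss of ethene to give 19, which re-enters at step 12.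

Step 9 (closure of the 21-membered sulfide). What may go wrong: intermolecular S-alkylation to oligomers, air oxidation of the thiolate to disulfide, or methanolysis of the benzylic bromide before the thioacetate is cleaved. The fallback builds both C–S bonds from a dibromide and sulfide ion, so no protected thiol has to be unmasked in the closing flask. It sets out from 9 and comes back at 14.
- Compound 9 would be reduced with NaBH4 in MeOH to the diol 13-{3-[2-(hydroxymethyl)-4,6-dimethoxyphenoxy]-5-methoxyphenyl}tridecan-1-ol F3.
- A double Appel reaction (CBr4, PPh3, CH2Cl2) would give the dibromide 1-(bromomethyl)-2-[3-(13-bromotridecyl)-5-methoxyphenoxy]-3,5-dimethoxybenzene F4.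
- Simultaneous slow addition of F4 and Na2S·9H2O to degassed EtOH/THF at high dilution should give first the benzylic thiolate and then, by intramolecular displacement of the primary bromide, sulfide 14, which re-enters at step 10.

Step 5 (Ullmann ether). What may go wrong: slow insertion of copper into the doubly ortho-substituted, electron-rich C–Br bond with competing hydrodebromination, or O-arylation of the primary alcohol. The fallback reverses the polarity of the coupling, so that the halide sits on unhindered ring A and the phenol on ring B. It sets out from ylide 6 (made from 4 as in step 3) and comes back at 9.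
- Purchased 2,4-dimethoxyphenol F5 would be ortho-formylated (MgCl2, Et3N, paraformaldehyde, MeCN, reflux) to 2-hydroxy-3,5-dimethoxybenzaldehyde F6.
- Ylide 6 would be condensed with purchased 3-bromo-5-methoxybenzaldehyde F7 to give (Z)-13-(3-bromo-5-methoxyphenyl)tridec-12-en-1-ol F8.
- The double bond of F8 would be reduced with diimide (p-toluenesulfonyl hydrazide, NaOAc, THF/H2O, reflux), which spares the aryl bromide, to give 13-(3-bromo-5-methoxyphenyl)tridecan-1-ol F9.
- Coupling of F6 with F9 (CuI, picolinic acid, K3PO4, DMSO, 90 °C) should give 9, which re-enters at step 6.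

**Further compounds**

F1 | step 11 | 2-[3-methoxy-5-(13-oxotridecyl)phenoxy]-3,5-dimethoxybenzaldehyde | COc1cc(CCCCCCCCCCCCC=O)cc(Oc2c(OC)cc(OC)cc2C=O)c1
F2 | step 11 | 1-ethenyl-3,5-dimethoxy-2-[3-methoxy-5-(tetradec-13-en-1-yl)phenoxy]benzene | COc1cc(CCCCCCCCCCCCC=C)cc(Oc2c(OC)cc(OC)cc2C=C)c1
F3 | step 9 | 13-{3-[2-(hydroxymethyl)-4,6-dimethoxyphenoxy]-5-methoxyphenyl}tridecan-1-ol | COc1cc(CCCCCCCCCCCCCO)cc(Oc2c(OC)cc(OC)cc2CO)c1
F4 | step 9 | 1-(bromomethyl)-2-[3-(13-bromotridecyl)-5-methoxyphenoxy]-3,5-dimethoxybenzene | COc1cc(CCCCCCCCCCCCCBr)cc(Oc2c(OC)cc(OC)cc2CBr)c1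
F5 | step 5 | 2,4-dimethoxyphenol (purchased) | COc1ccc(O)c(OC)c1
F6 | step 5 | 2-hydroxy-3,5-dimethoxybenzaldehyde | COc1cc(OC)c(O)c(C=O)c1
F7 | step 5 | 3-bromo-5-methoxybenzaldehyde (purchased) | COc1cc(Br)cc(C=O)c1
F8 | step 5 | (Z)-13-(3-bromo-5-methoxyphenyl)tridec-12-en-1-ol | COc1cc(Br)cc(/C=C\CCCCCCCCCCCO)c1
F9 | step 5 | 13-(3-bromo-5-methoxyphenyl)tridecan-1-ol | COc1cc(Br)cc(CCCCCCCCCCCCCO)c1
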